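## The problem

Manniflavanone (16) is a biflavanone in which C3 of an eriodictyol-type flavanone (unit 1) is bonded to C8 of a taxifolin-type dihydroflavonol (unit 2). The linking bond joins an sp3 carbon α to a ketone to an aromatic carbon that has oxygen substituents on both neighbours, so it is crowded and sits next to an enolisable position. There are four stereocentres: C2 and C3 of unit 2 (2R,3R, trans) and C2 and C3 of unit 1 (2R,3S, trans). The unit 2 pair is the C4-oxidised form of the C2/C3 pair of (+)-catechin and can be taken from the chiral pool. It is several bonds and a rotating aryl–C bond away from unit 1, so it cannot be relied on to control unit 1. In unit 1, C3 is benzylic and α to the carbonyl and will equilibrate, so only C2 must be set by a reagent; the trans relationship then follows thermodynamically, provided the C2–O1 bond is never broken. The main fragility is that both pyranone rings can open under base by enolisation and loss of the phenoxide, which erases C2. In addition, nine hydroxyl groups (two catechols, one secondary alcohol) must be masked and released without oxidation. The feature that allows the key step lies in ring C of unit 1: C2 carries a hydrogen, ring B and the ether oxygen O1, and is linked through O1–C8a–C4a–C4 to C3. C3 is the α-carbon of an aryl ketone and bears ring A of unit 2, so a carbene at C3 stands in a 1,6-relationship to a benzylic, oxygen-activated C–H bond of an aryl benzyl ether.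

## Retrosynthesis

**16 to 15.** The last operation is removal of all hydroxyl protecting groups from the nonasilyl ether 15; no skeletal bond is cut. Silyl ethers are chosen over benzyl or alkoxymethyl ethers because they place no activated C–H bond α to oxygen within reach of the carbene used one step earlier. They also come off under acidic fluoride conditions that do not enolise either ketone. The forward reaction must cleave nine Si–O bonds, one of them on a hindered secondary alcohol.

**15 to 13.** The C2–C3 bond of unit 1 is cut, opening ring C of unit 1 to the α-aryl-α-diazo ketone 13. This cut is preferred to the neighbouring O1–C2 or C4–C4a cuts of the same ring because it removes both stereocentres of unit 1 at once. It also leaves the crowded C3–C8 linkage as a carbene carbon already attached to unit 2. In the forward direction a chiral dirhodium carboxylate must select one of the two diastereotopic benzylic hydrogens, and the cis insertion product 14 must relax to trans 15. The precursor 13 has no stereocentre in unit 1 and one ring fewer.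

**13 to 12.** The diazo group is traced to the methylene of deoxybenzoin 12 by diazo transfer. The methylene lies between an aryl ring and an aryl ketone and is by far the most acidic site in 12, so direct transfer needs no activating group. The forward reaction must deprotonate this site without enolising the C4 ketone of unit 2.

**12 to 11 and 6.** The bond between C8 of unit 2 and the methylene carbon is cut, giving aryl bromide 11 and methyl ketone 6. Two neighbouring cuts were weighed. Cutting the ketone–ring A bond would call for a Friedel–Crafts acylation with an arylacetic acid, which acid-labile silyl and electron-rich benzyl ethers would not survive. An aryllithium addition is ruled out by the ketone in unit 2. The palladium-catalysed enolate arylation forms the crowded aryl–carbon bond at a primary carbon, is convergent, and is the only place where the two halves meet. It asks for oxidative addition at a doubly ortho-oxygenated bromide and a base mild enough for the flavanonol ketone of 11.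

**11 to 7.** Bromide 11 is traced through C4 alcohol 10 and bromoflavan 9 to the pentasilyl ether 8 of (+)-catechin (7). Catechin is preferred to taxifolin as the source for a regiochemical reason. In the flavan ether 8, electrophilic bromination is expected to go to C8, because C6 lies between two bulky silyloxy groups. In a 4-keto compound the choice between C6 and C8 is less clear. The C4 carbonyl is therefore added after bromination, by benzylic oxidation next to the trioxygenated ring and oxidation of the resulting alcohol. Both stereocentres of unit 2 come unchanged from 7.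

**6 to 5 and 3, then to 4 and 1.** Ketone 6 is cut at the benzylic O–CH2 bond into phenol 5 and benzyl alcohol 3, joined by a Mitsunobu etherification that needs no base. Phenol 5 comes from 2,4,6-trihydroxyacetophenone (4), the C-acetyl derivative of phloroglucinol. Its carbonyl chelates one ortho hydroxyl, which separates the three hydroxyls without any protecting-group exchange and fixes the acyl group next to the future ether oxygen. Alcohol 3 comes from 3,4-dihydroxybenzaldehyde (1) through silyl ether 2.

## Roads not taken

**Alternative 1:** The C3–C4 bond of unit 2 is cut. The dialdehyde A2 has an aromatic aldehyde on ring A of unit 2 and an α-aryloxy-α-aryl acetaldehyde side chain, and already carries the complete unit 1. A chiral triazolium-derived carbene catalyst would close it by intramolecular crossed benzoin reaction to the octakis(methoxymethyl) ether A1, with the labile side-chain stereocentre resolved dynamically.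
- Merits: the step is metal-free, needs no diazo compound, creates C3 and C2 of unit 2 in one catalytic operation, and leaves only eight small acetal groups to remove. In these respects it is better than the chosen plan.
- Weak points: the aromatic aldehyde that must become the acyl anion equivalent is flanked by two ortho substituents and is very electron-rich, so the aliphatic aldehyde is the more likely donor and would give the regioisomeric ketol. The product is a secondary α-hydroxy ketone that can tautomerise through the enediol. The base that generates the carbene acts on a substrate containing the doubly activated C3–H of unit 1.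
- Comparison: the key step is spent on two stereocentres that catechin supplies ready-made, and the hard part (unit 1 and the C3–C8 bond) must be built first and carried through. The chosen plan sets against this its use of the chiral pool for unit 2 and the fact that unit 1 is formed last.

**Alternative 2:** The C4–C4a bond of unit 2 is cut. The acid A4, activated as a mixed anhydride, would acylate the only free carbon ortho to the ether oxygen and close ring C of unit 2 to the nonabenzyl ether A3.
- Merits: the regiochemistry is enforced by substitution, the reagents are cheap, no chiral catalyst is needed in the closing step, benzyl ethers tolerate base far better than aryl silyl ethers, and the final hydrogenolysis is neutral. On robustness of protecting groups this road is better.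
- Weak points: an α-alkoxy acylium ion is prone to lose carbon monoxide, and the β-aryloxy group can be eliminated. The acid set free can cleave benzyl ethers on such electron-rich rings, especially the one peri to the new carbonyl. The closure creates no stereocentre, so both centres of unit 2 must be built in an open chain, including a hindered diaryl-methine ether to a 2,6-disubstituted phenol that is hard to form with clean inversion.
- Comparison: the route is longer in stereocontrolled steps and again requires unit 1 to be finished first. The chosen plan gives up the robustness of benzyl ethers, which it cannot use because their C–H bonds would compete for the carbene, but buys unit 2 with both centres in place.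

**Alternative 3:** The O1–C2 bond of unit 2 is cut. The epoxy ketone A6, made by asymmetric epoxidation of chalcone A7, would lose its single methoxymethyl group under acid, and the freed phenol would open the epoxide at the benzylic carbon with inversion to give the trans dihydroflavonol A5.
- Merits: this is the best precedented closure of all four plans. It is stereospecific, sets both centres of unit 2 from one epoxidation, and delivers the free C3 hydroxyl directly. As a single step it is safer than the carbene insertion.
- Weak points: chalcone A7 would be made by base-mediated condensation and epoxidised with a basic peroxide, both in the presence of unit 1, whose C3–H is doubly activated and whose ring opens under base. The electron-rich ring B gives the epoxide opening cationic character, which can erode the inversion and allow 5-exo closure to compete. The two units need two independent asymmetric events.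
- Comparison: like the other two, this road rebuilds what catechin already contains and exposes the finished unit 1 to base. The chosen plan accepts a less proven key step and nine silyl ethers in exchange for convergence and for creating the base-sensitive unit 1 only at the end.

Key step: step 11

## Remarks and assumptions

- TBS is tert-butyldimethylsilyl. Compound 4 is commercial as its hydrate and is used dried.
- Alcohol 10 is carried forward as a mixture of C4 epimers, since step 8 removes that centre.
- Rh2(S-PTTL)4 is assumed to favour the 2R product; if the sense proves opposite, the antipodal catalyst Rh2(R-PTTL)4 would be used in the same step.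

## Route

Step 1
Reactants: 1 3,4-dihydroxybenzaldehyde
Product: 2 3,4-bis(tert-butyldimethylsilyloxy)benzaldehyde
Conditions: TBSCl (2.4 equiv), imidazole, DMF, 23 °C
Reagents that add atoms: tert-butyldimethylsilyl chloride, CC(C)(C)[Si](C)(C)Cl
Why: Imidazole-promoted silylation of phenols; both catechol hydroxyls are unhindered and the aldehyde is inert.

Step 2
Reactants: 2 3,4-bis(tert-butyldimethylsilyloxy)benzaldehyde
Product: 3 [3,4-bis(tert-butyldimethylsilyloxy)phenyl]methanol
Conditions: NaBH4, THF/EtOH, 0 °C
Reagents that add atoms: none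
Why: Borohydride reduction of an aryl aldehyde; short exposure at 0 °C should leave the aryl silyl ethers intact.

Step 3
Reactants: 4 2,4,6-trihydroxyacetophenone
Product: 5 1-[2-hydroxy-4,6-bis(tert-butyldimethylsilyloxy)phenyl]ethanone
Conditions: TBSCl (2.1 equiv), imidazole, CH2Cl2/DMF, 0 °C
Reagents that add atoms: tert-butyldimethylsilyl chloride, CC(C)(C)[Si](C)(C)Cl
Why: Regioselective silylation: the para hydroxyl and the unchelated ortho hydroxyl react, while the hydroxyl hydrogen-bonded to the acetyl carbonyl is much less nucleophilic and should remain free.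

Step 4
Reactants: 5 1-[2-hydroxy-4,6-bis(tert-butyldimethylsilyloxy)phenyl]ethanone; 3 [3,4-bis(tert-butyldimethylsilyloxy)phenyl]methanol
Product: 6 1-[2-{[3,4-bis(tert-butyldimethylsilyloxy)phenyl]methoxy}-4,6-bis(tert-butyldimethylsilyloxy)phenyl]ethanone
Conditions: PPh3, DIAD, toluene/THF, 0 → 23 °C
Reagents that add atoms: none
Why: Mitsunobu etherification; the chelated phenol is acidic enough to act as pronucleophile toward the primary benzylic oxyphosphonium ion, and the neutral medium avoids the silyl loss that carbonate alkylation would risk.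

Step 5
Reactants: 7 (+)-catechin, (2R,3S)
Product: 8 (2R,3S)-3,5,7,3',4'-pentakis-O-(tert-butyldimethylsilyl)catechin
Conditions: TBSCl (7 equiv), imidazole, DMAP (cat.), DMF, 23 → 50 °C
Reagents that add atoms: tert-butyldimethylsilyl chloride, CC(C)(C)[Si](C)(C)Cl
Why: Exhaustive silylation of four phenols and the secondary alcohol; C2 and C3 are not touched.

Step 6
Reactants: 8 (2R,3S)-3,5,7,3',4'-pentakis-O-(tert-butyldimethylsilyl)catechin
Product: 9 (2R,3S)-8-bromo-3,5,7,3',4'-pentakis-O-(tert-butyldimethylsilyl)catechin
Conditions: NBS (1.05 equiv), CH2Cl2, −40 → 0 °C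
Reagents that add atoms: N-bromosuccinimide, O=C1CCC(=O)N1Br
Why: Electrophilic aromatic bromination of the phloroglucinol-type ring; C8 should be preferred, as is usual for fully etherified flavan-3-ols, because C6 lies between two bulky silyloxy groups.

Step 7
Reactants: 9 (2R,3S)-8-bromo-3,5,7,3',4'-pentakis-O-(tert-butyldimethylsilyl)catechin
Product: 10 (2R,3S)-8-bromo-4-hydroxy-3,5,7,3',4'-pentakis-O-(tert-butyldimethylsilyl)flavan (8-bromo flavan-3,4-diol pentasilyl ether, mixture of C4 epimers)
Conditions: DDQ (2.2 equiv), CH2Cl2/H2O (10:1), 0 → 23 °C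
Reagents that add atoms: water, O
Why: DDQ benzylic oxidation: hydride abstraction from C4 gives a cation stabilised by the ortho and para oxygens of ring A, which water traps; the C4 configuration is immaterial and any ketone 11 formed directly is carried along.

Step 8
Reactants: 10 (2R,3S)-8-bromo-4-hydroxy-3,5,7,3',4'-pentakis-O-(tert-butyldimethylsilyl)flavan
Product: 11 (2R,3R)-8-bromo-3,5,7,3',4'-pentakis-O-(tert-butyldimethylsilyl)taxifolin
Conditions: Dess–Martin periodinane (1.5 equiv), CH2Cl2, 0 → 23 °C
Reagents that add atoms: none
Why: Dess–Martin oxidation of a benzylic secondary alcohol under non-basic conditions; C3 is not enolised and keeps its spatial arrangement (the descriptor changes from S to R only because the priorities change).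

Step 9
Reactants: 11 (2R,3R)-8-bromo-3,5,7,3',4'-pentakis-O-(tert-butyldimethylsilyl)taxifolin; 6 1-[2-{[3,4-bis(tert-butyldimethylsilyloxy)phenyl]methoxy}-4,6-bis(tert-butyldimethylsilyloxy)phenyl]ethanone
Product: 12 (2R,3R)-8-{2-[2-{[3,4-bis(tert-butyldimethylsilyloxy)phenyl]methoxy}-4,6-bis(tert-butyldimethylsilyloxy)phenyl]-2-oxoethyl}-3,5,7,3',4'-pentakis-O-(tert-butyldimethylsilyl)taxifolin (the deoxybenzoin)
Conditions: Pd2(dba)3 (2.5 mol %), XPhos (6 mol %), anhydrous K3PO4 (2.5 equiv), 6 (1.3 equiv), toluene, 80 °C
Reagents that add atoms: none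
Why: Palladium-catalysed α-arylation of a methyl ketone enolate (Buchwald–Hartwig type) with a zerovalent palladium catalyst; the bulky biaryl phosphine supports oxidative addition at the hindered bromide and reductive elimination to a primary carbon. Insoluble phosphate is the mildest base known to work, the only α-hydrogen of the ketone in 11 is tertiary and hindered, and the product enolate is too crowded for a second arylation.

Step 10
Reactants: 12 the deoxybenzoin
Product: 13 (2R,3R)-8-{1-diazo-2-[2-{[3,4-bis(tert-butyldimethylsilyloxy)phenyl]methoxy}-4,6-bis(tert-butyldimethylsilyloxy)phenyl]-2-oxoethyl}-3,5,7,3',4'-pentakis-O-(tert-butyldimethylsilyl)taxifolin (the α-diazo ketone)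
Conditions: p-ABSA (1.5 equiv), DBU (1.5 equiv), MeCN/CH2Cl2, 0 °C, dark
Reagents that add atoms: 4-acetamidobenzenesulfonyl azide (p-ABSA), CC(=O)Nc1ccc(cc1)S(=O)(=O)N=[N+]=[N-]
Why: Regitz diazo transfer to a benzylic ketone; DBU reversibly deprotonates the aryl- and acyl-activated methylene, which is several pKa units more acidic than C3–H of unit 2, and the enolate attacks the terminal nitrogen of the sulfonyl azide.

Step 11
Reactants: 13 the α-diazo ketone
Product: 15 manniflavanone nonakis(tert-butyldimethylsilyl) ether (unit 1: 2R,3S; unit 2: 2R,3R), via cis insertion product 14 (not isolated)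
Conditions: Rh2(S-PTTL)4 (dirhodium tetrakis[N-phthaloyl-(S)-tert-leucinate], divalent rhodium; 2 mol %), toluene, 4 Å MS, slow addition of 13, −40 → 0 °C; then Et3N (0.3 equiv), 23 °C
Reagents that add atoms: none
Why: Rh2(S-PTTL)4 decomposes the diazo group of 13 with loss of N2 to a rhodium-bound aryl/acyl (donor/acceptor) carbenoid at C3 of unit 1, which inserts into one benzylic C–H bond of the aryl benzyl ether through a concerted, asynchronous three-centre transition state with hydride-transfer character, forming C2–C3. The closest known reaction type is the dirhodium-carboxylate-catalysed intramolecular C–H insertion of ortho-alkoxyaryl α-diazo ketones to chroman-4-ones, together with insertions of aryl diazo carbonyl compounds into benzyl ether C–H bonds under Rh2(S-PTTL)4. Ring C of unit 1 closes as a six-membered ring by 1,6-insertion (C3, C4, C4a, C8a, O1, C2), the usual 1,5-position being the ether oxygen itself. C2 is set by the chiral carboxylate ligands, which distinguish the two diastereotopic benzylic hydrogens; the stereocentres of unit 2 are remote and should only modulate this. C3 is set under thermodynamic control: the cis isomer 14 expected from the insertion epimerises through the enol on exposure to Et3N to the trans 2,3-diaryl arrangement of 15 without cleavage of the C2–O1 bond. The step needs selectivity for this C–H bond over oxonium ylide formation with [1,2]-benzyl shift and over all other C–H bonds. The target hydrogen is activated by both the ether oxygen and the electron-rich ring B, the aryl donor tempers the carbenoid, every other oxygen carries a silyl group with no activated C–H within reach, and C2–H of unit 2 could be reached only by forming a bridged ring.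

Step 12
Reactants: 15 manniflavanone nonakis(tert-butyldimethylsilyl) ether
Product: 16 manniflavanone
Conditions: HF·pyridine (excess), pyridine/THF, 0 → 23 °C, argon; quench with Me3SiOMe; Sephadex LH-20
Reagents that add atoms: none
Why: Fluoride-mediated cleavage of the eight aryl and one alkyl Si–O bonds; the acidic buffered medium avoids the enolate pathways (ring opening, C3 epimerisation) that basic fluoride could start, so all four stereocentres should be retained.

## Compound list

1 | 3,4-dihydroxybenzaldehyde | O=Cc1ccc(O)c(O)c1 | starting material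
2 | 3,4-bis(tert-butyldimethylsilyloxy)benzaldehyde | O=Cc1ccc(O[Si](C)(C)C(C)(C)C)c(O[Si](C)(C)C(C)(C)C)c1 | intermediate
3 | [3,4-bis(tert-butyldimethylsilyloxy)phenyl]methanol | OCc1ccc(O[Si](C)(C)C(C)(C)C)c(O[Si](C)(C)C(C)(C)C)c1 | intermediate
4 | 2,4,6-trihydroxyacetophenone | CC(=O)c1c(O)cc(O)cc1O | starting material
5 | 1-[2-hydroxy-4,6-bis(tert-butyldimethylsilyloxy)phenyl]ethanone | CC(=O)c1c(O)cc(O[Si](C)(C)C(C)(C)C)cc1O[Si](C)(C)C(C)(C)C | intermediate
6 | 1-[2-{[3,4-bis(tert-butyldimethylsilyloxy)phenyl]methoxy}-4,6-bis(tert-butyldimethylsilyloxy)phenyl]ethanone | CC(=O)c1c(O[Si](C)(C)C(C)(C)C)cc(O[Si](C)(C)C(C)(C)C)cc1OCc1ccc(O[Si](C)(C)C(C)(C)C)c(O[Si](C)(C)C(C)(C)C)c1 | intermediate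
7 | (+)-catechin, (2R,3S) | C1c2c(O)cc(O)cc2O[C@H](c2ccc(O)c(O)c2)[C@H]1O | starting material
8 | (2R,3S)-3,5,7,3',4'-pentakis-O-(tert-butyldimethylsilyl)catechin | C1c2c(O[Si](C)(C)C(C)(C)C)cc(O[Si](C)(C)C(C)(C)C)cc2O[C@H](c2ccc(O[Si](C)(C)C(C)(C)C)c(O[Si](C)(C)C(C)(C)C)c2)[C@H]1O[Si](C)(C)C(C)(C)C | intermediate
9 | (2R,3S)-8-bromo-3,5,7,3',4'-pentakis-O-(tert-butyldimethylsilyl)catechin | C1c2c(O[Si](C)(C)C(C)(C)C)cc(O[Si](C)(C)C(C)(C)C)c(Br)c2O[C@H](c2ccc(O[Si](C)(C)C(C)(C)C)c(O[Si](C)(C)C(C)(C)C)c2)[C@H]1O[Si](C)(C)C(C)(C)C | intermediate
10 | (2R,3S)-8-bromo-4-hydroxy-3,5,7,3',4'-pentakis-O-(tert-butyldimethylsilyl)flavan, mixture of C4 epimers (C4 left undefined) | OC1c2c(O[Si](C)(C)C(C)(C)C)cc(O[Si](C)(C)C(C)(C)C)c(Br)c2O[C@H](c2ccc(O[Si](C)(C)C(C)(C)C)c(O[Si](C)(C)C(C)(C)C)c2)[C@H]1O[Si](C)(C)C(C)(C)C | intermediate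
11 | (2R,3R)-8-bromo-3,5,7,3',4'-pentakis-O-(tert-butyldimethylsilyl)taxifolin | O=C1c2c(O[Si](C)(C)C(C)(C)C)cc(O[Si](C)(C)C(C)(C)C)c(Br)c2O[C@H](c2ccc(O[Si](C)(C)C(C)(C)C)c(O[Si](C)(C)C(C)(C)C)c2)[C@H]1O[Si](C)(C)C(C)(C)C | intermediate
12 | deoxybenzoin: (2R,3R)-8-{2-[2-{[3,4-bis(TBS-oxy)phenyl]methoxy}-4,6-bis(TBS-oxy)phenyl]-2-oxoethyl}-3,5,7,3',4'-pentakis-O-TBS-taxifolin | O=C1c2c(O[Si](C)(C)C(C)(C)C)cc(O[Si](C)(C)C(C)(C)C)c(CC(=O)c4c(O[Si](C)(C)C(C)(C)C)cc(O[Si](C)(C)C(C)(C)C)cc4OCc3ccc(O[Si](C)(C)C(C)(C)C)c(O[Si](C)(C)C(C)(C)C)c3)c2O[C@H](c2ccc(O[Si](C)(C)C(C)(C)C)c(O[Si](C)(C)C(C)(C)C)c2)[C@H]1O[Si](C)(C)C(C)(C)C | intermediate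
13 | α-diazo ketone: (2R,3R)-8-{1-diazo-2-[2-{[3,4-bis(TBS-oxy)phenyl]methoxy}-4,6-bis(TBS-oxy)phenyl]-2-oxoethyl}-3,5,7,3',4'-pentakis-O-TBS-taxifolin | O=C1c2c(O[Si](C)(C)C(C)(C)C)cc(O[Si](C)(C)C(C)(C)C)c(C(=[N+]=[N-])C(=O)c4c(O[Si](C)(C)C(C)(C)C)cc(O[Si](C)(C)C(C)(C)C)cc4OCc3ccc(O[Si](C)(C)C(C)(C)C)c(O[Si](C)(C)C(C)(C)C)c3)c2O[C@H](c2ccc(O[Si](C)(C)C(C)(C)C)c(O[Si](C)(C)C(C)(C)C)c2)[C@H]1O[Si](C)(C)C(C)(C)C | intermediate
14 | cis insertion product: nonakis(TBS) ether with unit 1 (2R,3R) and unit 2 (2R,3R) | O=C1c2c(O[Si](C)(C)C(C)(C)C)cc(O[Si](C)(C)C(C)(C)C)c([C@H]3C(=O)c4c(O[Si](C)(C)C(C)(C)C)cc(O[Si](C)(C)C(C)(C)C)cc4O[C@H]3c3ccc(O[Si](C)(C)C(C)(C)C)c(O[Si](C)(C)C(C)(C)C)c3)c2O[C@H](c2ccc(O[Si](C)(C)C(C)(C)C)c(O[Si](C)(C)C(C)(C)C)c2)[C@H]1O[Si](C)(C)C(C)(C)C | intermediate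
15 | manniflavanone nonakis(tert-butyldimethylsilyl) ether, unit 1 (2R,3S), unit 2 (2R,3R) | O=C1c2c(O[Si](C)(C)C(C)(C)C)cc(O[Si](C)(C)C(C)(C)C)c([C@@H]3C(=O)c4c(O[Si](C)(C)C(C)(C)C)cc(O[Si](C)(C)C(C)(C)C)cc4O[C@H]3c3ccc(O[Si](C)(C)C(C)(C)C)c(O[Si](C)(C)C(C)(C)C)c3)c2O[C@H](c2ccc(O[Si](C)(C)C(C)(C)C)c(O[Si](C)(C)C(C)(C)C)c2)[C@H]1O[Si](C)(C)C(C)(C)C | intermediate
16 | manniflavanone | O=C1c2c(O)cc(O)c([C@@H]3C(=O)c4c(O)cc(O)cc4O[C@H]3c3ccc(O)c(O)c3)c2O[C@H](c2ccc(O)c(O)c2)[C@H]1O | target

## Step count and least certain steps

Total step count: 12. Longest linear sequence: 8 steps (steps 5 to 12, from 7 to 16).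

**Step 11 (key step).** The most likely failure is diversion of the carbenoid: the lone pair of the benzylic ether oxygen can attack it to give a five-membered oxonium ylide, which rearranges by [1,2]-benzyl shift. A second possibility is poor discrimination between the two benzylic hydrogens, because a carbenoid flanked by two doubly ortho-substituted aryl groups may fit badly into the chiral ligand pocket. The fallback forms the same C2–C3 bond by condensation chemistry and sets out from 12. Hydrogenolysis (H2, Pd/C, EtOAc) removes the ring B benzyl group to give the 2-hydroxy deoxybenzoin F1. Amine-mediated condensation of F1 with aldehyde 2 (pyrrolidine, toluene, molecular sieves), followed by 6-endo oxa-Michael closure of the resulting enone, is the known route to 2-aryl isoflavanones. It should give the trans ring under thermodynamic control and comes back to the route at 15. The unit 1 diastereomer F2 (2S,3R) would form alongside and would be removed by chromatography; the two differ as diastereomers because unit 2 is enantiopure.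

**Step 9.** The most likely failure is enolisation of the C4 ketone of 11 by phosphate at 80 °C, leading to ring opening and loss of the C2/C3 configuration. Slow oxidative addition at the doubly ortho-oxygenated bromide and partial loss of phenolic silyl groups would aggravate this. The fallback moves the coupling ahead of the C4 oxidation and sets out from 9 and 6. Under the same palladium catalysis, now free to use higher temperature because no enolisable ring ketone is present, they should give the flavan-level deoxybenzoin F3. DDQ in wet CH2Cl2 would then give the C4 alcohol F4, and Dess–Martin oxidation returns to the route at 12. This order is second choice because the DDQ step must then spare the electron-rich benzyl ether of ring B.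

**Step 10.** The most likely failure is that transfer to the hindered methylene is slow, so that DBU has time to enolise the unit 2 ketone or strip phenolic silyl groups. The fallback avoids free base and sets out from 12. Heating with N,N-dimethylformamide dimethyl acetal should give the enaminone F5. Tosyl azide then delivers the diazo group by cycloaddition and cycloreversion, releasing a sulfonyl formamidine, and the sequence comes back to the route at 13.

**Step 12.** The most likely failure is slow cleavage of the hindered secondary silyl ether at C3 of unit 2, which forces long reaction times during which the free catechols oxidise and the polar product is lost on isolation. The fallback uses an acetate relay and sets out from 15. After HF·pyridine the crude polyphenol is acetylated in the same flask (Ac2O, pyridine, DMAP) to manniflavanone nonaacetate F6, which can be purified on silica. Acidic methanolysis (HCl in MeOH) then releases the phenols without base and comes back to the route at 16.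

## Further compounds

F1 | step 11 | 2-hydroxy deoxybenzoin (12 without the ring B benzyl group) | O=C1c2c(O[Si](C)(C)C(C)(C)C)cc(O[Si](C)(C)C(C)(C)C)c(CC(=O)c3c(O[Si](C)(C)C(C)(C)C)cc(O[Si](C)(C)C(C)(C)C)cc3O)c2O[C@H](c2ccc(O[Si](C)(C)C(C)(C)C)c(O[Si](C)(C)C(C)(C)C)c2)[C@H]1O[Si](C)(C)C(C)(C)C
F2 | step 11 | diastereomer of 15 with unit 1 (2S,3R) and unit 2 (2R,3R) | O=C1c2c(O[Si](C)(C)C(C)(C)C)cc(O[Si](C)(C)C(C)(C)C)c([C@H]3C(=O)c4c(O[Si](C)(C)C(C)(C)C)cc(O[Si](C)(C)C(C)(C)C)cc4O[C@@H]3c3ccc(O[Si](C)(C)C(C)(C)C)c(O[Si](C)(C)C(C)(C)C)c3)c2O[C@H](c2ccc(O[Si](C)(C)C(C)(C)C)c(O[Si](C)(C)C(C)(C)C)c2)[C@H]1O[Si](C)(C)C(C)(C)C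
F3 | step 9 | flavan-level deoxybenzoin (12 with CH2 at C4 of unit 2; 2R,3S) | C1c2c(O[Si](C)(C)C(C)(C)C)cc(O[Si](C)(C)C(C)(C)C)c(CC(=O)c4c(O[Si](C)(C)C(C)(C)C)cc(O[Si](C)(C)C(C)(C)C)cc4OCc3ccc(O[Si](C)(C)C(C)(C)C)c(O[Si](C)(C)C(C)(C)C)c3)c2O[C@H](c2ccc(O[Si](C)(C)C(C)(C)C)c(O[Si](C)(C)C(C)(C)C)c2)[C@H]1O[Si](C)(C)C(C)(C)C
F4 | step 9 | C4 alcohol of F3, mixture of C4 epimers (C4 left undefined) | OC1c2c(O[Si](C)(C)C(C)(C)C)cc(O[Si](C)(C)C(C)(C)C)c(CC(=O)c4c(O[Si](C)(C)C(C)(C)C)cc(O[Si](C)(C)C(C)(C)C)cc4OCc3ccc(O[Si](C)(C)C(C)(C)C)c(O[Si](C)(C)C(C)(C)C)c3)c2O[C@H](c2ccc(O[Si](C)(C)C(C)(C)C)c(O[Si](C)(C)C(C)(C)C)c2)[C@H]1O[Si](C)(C)C(C)(C)C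
F5 | step 10 | enaminone of 12 (dimethylaminomethylene at the former methylene; alkene geometry not assigned) | O=C1c2c(O[Si](C)(C)C(C)(C)C)cc(O[Si](C)(C)C(C)(C)C)c(C(=CN(C)C)C(=O)c4c(O[Si](C)(C)C(C)(C)C)cc(O[Si](C)(C)C(C)(C)C)cc4OCc3ccc(O[Si](C)(C)C(C)(C)C)c(O[Si](C)(C)C(C)(C)C)c3)c2O[C@H](c2ccc(O[Si](C)(C)C(C)(C)C)c(O[Si](C)(C)C(C)(C)C)c2)[C@H]1O[Si](C)(C)C(C)(C)C
F6 | step 12 | manniflavanone nonaacetate | O=C1c2c(OC(C)=O)cc(OC(C)=O)c([C@@H]3C(=O)c4c(OC(C)=O)cc(OC(C)=O)cc4O[C@H]3c3ccc(OC(C)=O)c(OC(C)=O)c3)c2O[C@H](c2ccc(OC(C)=O)c(OC(C)=O)c2)[C@H]1OC(C)=O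
A1 | alternative 1 | manniflavanone octakis(methoxymethyl) ether with free C3 hydroxyl in unit 2 | O=C1c2c(OCOC)cc(OCOC)c([C@@H]3C(=O)c4c(OCOC)cc(OCOC)cc4O[C@H]3c3ccc(OCOC)c(OCOC)c3)c2O[C@H](c2ccc(OCOC)c(OCOC)c2)[C@H]1O
A2 | alternative 1 | dialdehyde precursor (aryl aldehyde plus α-aryloxy-α-aryl acetaldehyde, side-chain centre epimerisable and left undefined) | O=Cc1c(OCOC)cc(OCOC)c([C@@H]2C(=O)c3c(OCOC)cc(OCOC)cc3O[C@H]2c2ccc(OCOC)c(OCOC)c2)c1OC(C=O)c1ccc(OCOC)c(OCOC)c1
A3 | alternative 2 | manniflavanone nonabenzyl ether | O=C1c2c(OCc5ccccc5)cc(OCc5ccccc5)c([C@@H]3C(=O)c4c(OCc5ccccc5)cc(OCc5ccccc5)cc4O[C@H]3c3ccc(OCc5ccccc5)c(OCc5ccccc5)c3)c2O[C@H](c2ccc(OCc5ccccc5)c(OCc5ccccc5)c2)[C@H]1OCc5ccccc5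
A4 | alternative 2 | 3-aryl-3-aryloxy-2-benzyloxypropanoic acid precursor | c1c(OCc2ccccc2)cc(OCc2ccccc2)c([C@@H]2C(=O)c3c(OCc4ccccc4)cc(OCc4ccccc4)cc3O[C@H]2c2ccc(OCc3ccccc3)c(OCc3ccccc3)c2)c1O[C@H](c1ccc(OCc2ccccc2)c(OCc2ccccc2)c1)[C@H](C(=O)O)OCc1ccccc1
A5 | alternative 3 | manniflavanone octabenzyl ether with free C3 hydroxyl in unit 2 | O=C1c2c(OCc5ccccc5)cc(OCc5ccccc5)c([C@@H]3C(=O)c4c(OCc5ccccc5)cc(OCc5ccccc5)cc4O[C@H]3c3ccc(OCc5ccccc5)c(OCc5ccccc5)c3)c2O[C@H](c2ccc(OCc5ccccc5)c(OCc5ccccc5)c2)[C@H]1O
A6 | alternative 3 | trans epoxy ketone precursor with one methoxymethyl ether | O=C(c1c(OCc2ccccc2)cc(OCc2ccccc2)c([C@@H]2C(=O)c3c(OCc4ccccc4)cc(OCc4ccccc4)cc3O[C@H]2c2ccc(OCc3ccccc3)c(OCc3ccccc3)c2)c1OCOC)[C@@H]1O[C@H]1c1ccc(OCc2ccccc2)c(OCc2ccccc2)c1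
A7 | alternative 3 | (E)-chalcone from which A6 would be made | O=C(c1c(OCc2ccccc2)cc(OCc2ccccc2)c([C@@H]2C(=O)c3c(OCc4ccccc4)cc(OCc4ccccc4)cc3O[C@H]2c2ccc(OCc3ccccc3)c(OCc3ccccc3)c2)c1OCOC)/C=C/c1ccc(OCc2ccccc2)c(OCc2ccccc2)c1
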